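The oxane ring (O1, C2–C6) is closed last, at C2–C3: the bond between the ring CH that carries the acrylic acid and the neighbouring ring CH2. The key step exploits that C2 is both α to the ring oxygen and allylic to the exocyclic methylene of the acrylate. In the open-chain precursor C2 is therefore the oxygen-bearing β-carbon of a 3-alkoxy-2-(phenylsulfonylmethyl)acrylate, and C3 is unmasked as a primary radical by photoredox decarboxylation. One 6-exo radical addition with loss of a sulfonyl radical closes the ring, sets C2 trans to the C5 side chain and unveils the 2-substituted acrylate. C5 comes from an auxiliary-controlled Michael addition, the triene chain from farnesyl bromide.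

Key step: step 10

Assumption: methyl (E)-3-methoxy-2-methylacrylate (1) is taken as a catalogue chemical, and the enol ether of 18 to 21 is drawn as the Z isomer although either geometry should converge in step 10.

Step 1
Reactants: 1 methyl (E)-3-methoxy-2-methylacrylate
Product: 2 methyl (Z)-2-(bromomethyl)-3-methoxyacrylate
Conditions: NBS, AIBN (cat.), PhCF3, 80 °C
Reagents that add atoms: N-bromosuccinimide, O=C1CCC(=O)N1Br
Why: Wohl–Ziegler bromination should take place at the only allylic position, whose radical is stabilised by both the ester and the enol ether, with the double bond left in place.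

Step 2
Reactants: 2 methyl (Z)-2-(bromomethyl)-3-methoxyacrylate
Product: 3 methyl (Z)-3-methoxy-2-[(phenylsulfonyl)methyl]acrylate
Conditions: PhSO2Na, DMF, 23 °C
Reagents that add atoms: sodium benzenesulfinate, [Na+].[O-]S(=O)c1ccccc1
Why: SN2 displacement of the activated allylic bromide by the soft sulfur atom of the sulfinate (S-alkylation) should give the allyl sulfone.

Step 3
Reactants: 4 (2E,6E)-farnesyl bromide; 5 3-chloropropan-1-ol
Product: 8 (5E,9E)-6,10,14-trimethylpentadeca-5,9,13-trien-1-ol, via chloromagnesium 3-chloropropan-1-olate 6 (not isolated), via 3-(chloromagnesiooxy)propylmagnesium chloride 7 (not isolated)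
Conditions: 5, i-PrMgCl, THF, −20 °C; Mg, THF, reflux; then 4, Li2CuCl4 (3 mol %), THF, −20 to 0 °C; 1 M HCl, 0 °C
Reagents that add atoms: none
Why: The alkoxide-protected three-carbon Grignard reagent, made by deprotonation and magnesium insertion, should couple with the primary allylic bromide under Li2CuCl4 catalysis at the α-carbon (SN2) with retention of both E alkenes.

Step 4
Reactants: 8 (5E,9E)-6,10,14-trimethylpentadeca-5,9,13-trien-1-ol
Product: 10 (5E,9E)-6,10,14-trimethylpentadeca-5,9,13-trienoic acid, via (5E,9E)-6,10,14-trimethylpentadeca-5,9,13-trienal 9 (not isolated)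
Conditions: TEMPO (cat.), PhI(OAc)2, MeCN/H2O (1:1), 23 °C
Reagents that add atoms: water, O
Why: Oxoammonium oxidation of the primary alcohol gives the aldehyde, whose hydrate is oxidised on to the acid, while the isolated trisubstituted alkenes should stay untouched.

Step 5
Reactants: 10 (5E,9E)-6,10,14-trimethylpentadeca-5,9,13-trienoic acid; 11 (R)-4-benzyl-1,3-oxazolidin-2-one
Product: 13 (4R)-4-benzyl-3-[(5E,9E)-6,10,14-trimethylpentadeca-5,9,13-trienoyl]-1,3-oxazolidin-2-one, via pivalic mixed anhydride 12 (not isolated)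
Conditions: PivCl, Et3N, THF, −20 °C; then 11, LiCl, −20 to 23 °C
Reagents that add atoms: none
Why: N-Acylation through the mixed anhydride should occur at the unhindered acyl group, because the pivaloyl carbonyl is shielded by its tert-butyl group.

Step 6
Reactants: 13 (4R)-4-benzyl-3-[(5E,9E)-6,10,14-trimethylpentadeca-5,9,13-trienoyl]-1,3-oxazolidin-2-one; 14 tert-butyl acrylate
Product: 16 tert-butyl (4S,7E,11E)-4-[(4R)-4-benzyl-2-oxo-1,3-oxazolidine-3-carbonyl]-8,12,16-trimethylheptadeca-7,11,15-trienoate, via chlorotitanium (Z)-enolate 15 (not isolated)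
Conditions: TiCl4, i-Pr2NEt, CH2Cl2, 0 °C; then 14, 0 °C; aq. NH4Cl
Reagents that add atoms: none
Why: Soft enolisation gives the chelated (Z)-titanium enolate, and Michael addition to the acrylate on the face opposite the benzyl group of the (R)-auxiliary should set the 4S centre, the later C5 of the ring.

Step 7
Reactants: 16 tert-butyl (4S,7E,11E)-4-[(4R)-4-benzyl-2-oxo-1,3-oxazolidine-3-carbonyl]-8,12,16-trimethylheptadeca-7,11,15-trienoate
Product: 17 tert-butyl (4S,7E,11E)-4-(hydroxymethyl)-8,12,16-trimethylheptadeca-7,11,15-trienoate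
Conditions: LiBH4, MeOH (1 equiv), Et2O, 0 °C
Reagents that add atoms: none
Why: Borohydride reduction of the activated exocyclic imide carbonyl should release the primary alcohol and the auxiliary, while the hindered tert-butyl ester, the alkenes and the stereocentre stay untouched.

Step 8
Reactants: 17 tert-butyl (4S,7E,11E)-4-(hydroxymethyl)-8,12,16-trimethylheptadeca-7,11,15-trienoate; 3 methyl (Z)-3-methoxy-2-[(phenylsulfonyl)methyl]acrylate
Product: 18 tert-butyl (4S,7E,11E)-4-({[(1Z)-3-methoxy-3-oxo-2-(phenylsulfonylmethyl)prop-1-en-1-yl]oxy}methyl)-8,12,16-trimethylheptadeca-7,11,15-trienoate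
Conditions: 3 (3 equiv), PPTS (cat.), toluene, 5 Å molecular sieves, 90 °C
Reagents that add atoms: none
Why: Acid-catalysed trans-etherification of the 3-methoxyacrylate (protonation, mixed acetal, loss of methanol) should be driven to the primary alkyl enol ether by removal of methanol.

Step 9
Reactants: 18 tert-butyl (4S,7E,11E)-4-({[(1Z)-3-methoxy-3-oxo-2-(phenylsulfonylmethyl)prop-1-en-1-yl]oxy}methyl)-8,12,16-trimethylheptadeca-7,11,15-trienoate
Product: 20 (4S,7E,11E)-4-({[(1Z)-3-methoxy-3-oxo-2-(phenylsulfonylmethyl)prop-1-en-1-yl]oxy}methyl)-8,12,16-trimethylheptadeca-7,11,15-trienoic acid, via trimethylsilyl ester 19 (not isolated)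
Conditions: TMSOTf, 2,6-lutidine, CH2Cl2, 0 °C; then pH 5 phosphate buffer
Reagents that add atoms: none
Why: Silyl triflate cleaves the tert-butyl ester by loss of 2-methylpropene under lutidine buffering, so that no free acid should reach the enol ether or the trisubstituted alkenes, and the silyl ester hydrolyses at work-up.

Step 10
Reactants: 20 (4S,7E,11E)-4-({[(1Z)-3-methoxy-3-oxo-2-(phenylsulfonylmethyl)prop-1-en-1-yl]oxy}methyl)-8,12,16-trimethylheptadeca-7,11,15-trienoic acid
Product: 22 methyl 2-[(2R,5S)-5-[(3E,7E)-4,8,12-trimethyltrideca-3,7,11-trien-1-yl]oxan-2-yl]prop-2-enoate, via N-acyloxyphthalimide ester 21 (not isolated)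
Conditions: N-hydroxyphthalimide, DIC, DMAP (cat.), CH2Cl2, 23 °C; then Ru(bpy)3(PF6)2 (1 mol %), diethyl 2,6-dimethyl-1,4-dihydropyridine-3,5-dicarboxylate, i-Pr2NEt, CH2Cl2 (0.01 M), 450 nm LEDs, 23 °C
Reagents that add atoms: none
Why: Proposed new method: single-electron reduction of the in-situ N-acyloxyphthalimide 21 by the photoreduced ruthenium catalyst releases CO2, phthalimide anion and the primary C3 radical, which adds to the oxygen-bearing β-carbon C2 of the 3-alkoxy-2-(phenylsulfonylmethyl)acrylate; the α-ester radical so formed expels PhSO2• by β-scission, which leaves the exo-methylene ester, and the sulfonyl radical is reduced to sulfinate, closing the catalytic cycle (an intramolecular SH2′ allyl transfer). The closest known reaction types are the 6-exo radical cyclisation of β-alkoxyacrylates to 2-substituted oxanes and the photoredox decarboxylative allylation of N-acyloxyphthalimides with 2-(sulfonylmethyl)acrylates by addition–fragmentation; what is untested is their merger on one acceptor with attack at its alkoxy-substituted terminus. The oxane ring closes in the 6-exo-trig mode. The new C2 centre is set by the existing C5 centre through a chair-like transition state in which the homofarnesyl chain and the acceptor alkene are both equatorial, which should favour the 2,5-trans (2R,5S) ring. The step needs the nucleophilic primary radical to choose the electron-poor enol ether over the three trisubstituted alkenes, which polarity matching and the fast activated 6-exo closure should secure, and it needs fragmentation to outrun hydrogen transfer from the dihydropyridine, which the weak β C–S bond and high dilution should secure.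

Step 11
Reactants: 22 methyl 2-[(2R,5S)-5-[(3E,7E)-4,8,12-trimethyltrideca-3,7,11-trien-1-yl]oxan-2-yl]prop-2-enoate
Product: 23 rhopaloic acid A, 2-[(2R,5S)-5-[(3E,7E)-4,8,12-trimethyltrideca-3,7,11-trien-1-yl]oxan-2-yl]prop-2-enoic acid
Conditions: LiOH, THF/H2O (3:1), 23 °C; then 1 M HCl to pH 3
Reagents that add atoms: lithium hydroxide, [Li+].[OH-]
Why: Saponification of the methyl ester should proceed without epimerisation, because the acrylate has no α-hydrogen and C2 carries no acidifying group.

Compound list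

1 | methyl (E)-3-methoxy-2-methylacrylate | CO/C=C(\C)C(=O)OC | starting material
2 | methyl (Z)-2-(bromomethyl)-3-methoxyacrylate | CO/C=C(\CBr)C(=O)OC | intermediate
3 | methyl (Z)-3-methoxy-2-[(phenylsulfonyl)methyl]acrylate | CO/C=C(\CS(=O)(=O)c1ccccc1)C(=O)OC | intermediate
4 | (2E,6E)-farnesyl bromide, (2E,6E)-1-bromo-3,7,11-trimethyldodeca-2,6,10-triene | BrC/C=C(\C)CC/C=C(\C)CCC=C(C)C | starting material
5 | 3-chloropropan-1-ol | OCCCCl | starting material
6 | chloromagnesium 3-chloropropan-1-olate | ClCCCO[Mg]Cl | intermediate (not isolated)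
7 | 3-(chloromagnesiooxy)propylmagnesium chloride | Cl[Mg]CCCO[Mg]Cl | intermediate (not isolated)
8 | (5E,9E)-6,10,14-trimethylpentadeca-5,9,13-trien-1-ol | OCCCC/C=C(\C)CC/C=C(\C)CCC=C(C)C | intermediate
9 | (5E,9E)-6,10,14-trimethylpentadeca-5,9,13-trienal | O=CCCC/C=C(\C)CC/C=C(\C)CCC=C(C)C | intermediate (not isolated)
10 | (5E,9E)-6,10,14-trimethylpentadeca-5,9,13-trienoic acid | OC(=O)CCC/C=C(\C)CC/C=C(\C)CCC=C(C)C | intermediate
11 | (R)-4-benzyl-1,3-oxazolidin-2-one | O=C1N[C@H](Cc2ccccc2)CO1 | starting material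
12 | (5E,9E)-6,10,14-trimethylpentadeca-5,9,13-trienoic pivalic anhydride | CC(C)(C)C(=O)OC(=O)CCC/C=C(\C)CC/C=C(\C)CCC=C(C)C | intermediate (not isolated)
13 | (4R)-4-benzyl-3-[(5E,9E)-6,10,14-trimethylpentadeca-5,9,13-trienoyl]-1,3-oxazolidin-2-one | O=C(CCC/C=C(\C)CC/C=C(\C)CCC=C(C)C)N1C(=O)OC[C@H]1Cc1ccccc1 | intermediate
14 | tert-butyl acrylate | C=CC(=O)OC(C)(C)C | starting material
15 | trichlorotitanium (Z)-enolate of 13 | Cl[Ti](Cl)(Cl)O/C(N1C(=O)OC[C@H]1Cc1ccccc1)=C\CC/C=C(\C)CC/C=C(\C)CCC=C(C)C | intermediate (not isolated)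
16 | tert-butyl (4S,7E,11E)-4-[(4R)-4-benzyl-2-oxo-1,3-oxazolidine-3-carbonyl]-8,12,16-trimethylheptadeca-7,11,15-trienoate | CC(C)(C)OC(=O)CC[C@H](CC/C=C(\C)CC/C=C(\C)CCC=C(C)C)C(=O)N1C(=O)OC[C@H]1Cc1ccccc1 | intermediate
17 | tert-butyl (4S,7E,11E)-4-(hydroxymethyl)-8,12,16-trimethylheptadeca-7,11,15-trienoate | CC(C)(C)OC(=O)CC[C@H](CC/C=C(\C)CC/C=C(\C)CCC=C(C)C)CO | intermediate
18 | tert-butyl (4S,7E,11E)-4-({[(1Z)-3-methoxy-3-oxo-2-(phenylsulfonylmethyl)prop-1-en-1-yl]oxy}methyl)-8,12,16-trimethylheptadeca-7,11,15-trienoate | CC(C)(C)OC(=O)CC[C@H](CC/C=C(\C)CC/C=C(\C)CCC=C(C)C)CO/C=C(\CS(=O)(=O)c1ccccc1)C(=O)OC | intermediate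
19 | trimethylsilyl ester of 20 | C[Si](C)(C)OC(=O)CC[C@H](CC/C=C(\C)CC/C=C(\C)CCC=C(C)C)CO/C=C(\CS(=O)(=O)c1ccccc1)C(=O)OC | intermediate (not isolated)
20 | (4S,7E,11E)-4-({[(1Z)-3-methoxy-3-oxo-2-(phenylsulfonylmethyl)prop-1-en-1-yl]oxy}methyl)-8,12,16-trimethylheptadeca-7,11,15-trienoic acid | OC(=O)CC[C@H](CC/C=C(\C)CC/C=C(\C)CCC=C(C)C)CO/C=C(\CS(=O)(=O)c1ccccc1)C(=O)OC | intermediate
21 | 1,3-dioxoisoindolin-2-yl ester of 20 | O=C(CC[C@H](CC/C=C(\C)CC/C=C(\C)CCC=C(C)C)CO/C=C(\CS(=O)(=O)c1ccccc1)C(=O)OC)ON1C(=O)c2ccccc2C1=O | intermediate (not isolated)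
22 | methyl 2-[(2R,5S)-5-[(3E,7E)-4,8,12-trimethyltrideca-3,7,11-trien-1-yl]oxan-2-yl]prop-2-enoate | C=C(C(=O)OC)[C@H]1CC[C@H](CC/C=C(\C)CC/C=C(\C)CCC=C(C)C)CO1 | intermediate
23 | rhopaloic acid A, 2-[(2R,5S)-5-[(3E,7E)-4,8,12-trimethyltrideca-3,7,11-trien-1-yl]oxan-2-yl]prop-2-enoic acid | C=C(C(=O)O)[C@H]1CC[C@H](CC/C=C(\C)CC/C=C(\C)CCC=C(C)C)CO1 | target

Total step count: 11.
Longest linear sequence: 9 steps (steps 3 to 11, from farnesyl bromide 4).

Steps most likely to fail

1. Step 10 (labelled step).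
- What may go wrong: hydrogen-atom transfer to the C3 radical before ring closure, or to the α-ester radical before fragmentation. The sulfonyl radical may add reversibly to the chain alkenes with loss of E geometry. Trans/cis control at C2 may be weak.
- Fallback (known chemistry, sulfone-free): the ring is closed at the same bond by the established hydrogen-terminated radical cyclisation of a plain β-alkoxyacrylate, and the methylene is added afterwards. It sets out from alcohol 17.
- Conjugate addition to methyl propiolate (N-methylmorpholine, CH2Cl2) should give the (E)-β-alkoxyacrylate tert-butyl ester F1.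
- TMSOTf/2,6-lutidine gives the trimethylsilyl ester F2 and, after buffer, the carboxylic acid F3.
- N-Hydroxyphthalimide/DIC gives the N-acyloxyphthalimide F4. Under Ru(bpy)3(PF6)2, the dihydropyridine, i-Pr2NEt and blue light it should cyclise 6-exo with hydrogen transfer to the methyl oxan-2-ylacetate F5.
- LiN(SiMe3)2 (THF, −78 °C) and dimethylmethyleneammonium iodide give the Mannich base F6, MeI gives the trimethylammonium iodide F7, and DBU eliminates trimethylamine.
- The fallback comes back to the route at methyl ester 22.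

2. Step 8.
- What may go wrong: protonation of the acceptor-flanked enol ether may be too slow, so that the exchange stalls. Acid and heat may lactonise 17 with loss of the tert-butyl group.
- Fallback (O-alkylation under basic conditions in place of acid-catalysed exchange): it sets out from alcohol 17.
- Tf2O and 2,6-di-tert-butyl-4-methylpyridine (CH2Cl2, −78 °C) give the primary triflate F8.
- Separately, sulfone 3 is hydrolysed (1 M HCl, THF) to methyl 2-formyl-3-(phenylsulfonyl)propanoate F9, which NaH in DMF converts into the sodium enolate F10.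
- O-Alkylation of F10 by the hard triflate F8 in the polar aprotic solvent should give the enol ether.
- The fallback comes back to the route at 18.

3. Step 6.
- What may go wrong: the Lewis acid may protonate or cyclise the triene. Conjugate addition may be incomplete, with erosion of facial control.
- Fallback (alkylation of the sodium enolate, then adjustment of the oxidation level, in place of the Lewis-acid Michael addition): it sets out from imide 13.
- NaN(SiMe3)2 (THF, −78 °C) and allyl iodide should give the (2S)-allyl imide F11.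
- 9-BBN (THF), selective for the terminal alkene, followed by NaBO3·4H2O gives the primary alcohol F12.
- TEMPO (cat.)/PhI(OAc)2 in MeCN/H2O gives the carboxylic acid F13, which Boc2O, DMAP (cat.) and t-BuOH convert into the tert-butyl ester.
- The fallback comes back to the route at 16.

Further compounds

F1 | step 10 | tert-butyl (4S,7E,11E)-4-({[(1E)-3-methoxy-3-oxoprop-1-en-1-yl]oxy}methyl)-8,12,16-trimethylheptadeca-7,11,15-trienoate | CC(C)(C)OC(=O)CC[C@H](CC/C=C(\C)CC/C=C(\C)CCC=C(C)C)CO/C=C/C(=O)OC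
F2 | step 10 | trimethylsilyl ester of F3 | C[Si](C)(C)OC(=O)CC[C@H](CC/C=C(\C)CC/C=C(\C)CCC=C(C)C)CO/C=C/C(=O)OC
F3 | step 10 | (4S,7E,11E)-4-({[(1E)-3-methoxy-3-oxoprop-1-en-1-yl]oxy}methyl)-8,12,16-trimethylheptadeca-7,11,15-trienoic acid | OC(=O)CC[C@H](CC/C=C(\C)CC/C=C(\C)CCC=C(C)C)CO/C=C/C(=O)OC
F4 | step 10 | 1,3-dioxoisoindolin-2-yl ester of F3 | O=C(CC[C@H](CC/C=C(\C)CC/C=C(\C)CCC=C(C)C)CO/C=C/C(=O)OC)ON1C(=O)c2ccccc2C1=O
F5 | step 10 | methyl 2-[(2R,5S)-5-[(3E,7E)-4,8,12-trimethyltrideca-3,7,11-trien-1-yl]oxan-2-yl]acetate | COC(=O)C[C@H]1CC[C@H](CC/C=C(\C)CC/C=C(\C)CCC=C(C)C)CO1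
F6 | step 10 | methyl 3-(dimethylamino)-2-[(2R,5S)-5-[(3E,7E)-4,8,12-trimethyltrideca-3,7,11-trien-1-yl]oxan-2-yl]propanoate | COC(=O)C(CN(C)C)[C@H]1CC[C@H](CC/C=C(\C)CC/C=C(\C)CCC=C(C)C)CO1
F7 | step 10 | 3-methoxy-N,N,N-trimethyl-3-oxo-2-[(2R,5S)-5-[(3E,7E)-4,8,12-trimethyltrideca-3,7,11-trien-1-yl]oxan-2-yl]propan-1-aminium iodide | COC(=O)C(C[N+](C)(C)C)[C@H]1CC[C@H](CC/C=C(\C)CC/C=C(\C)CCC=C(C)C)CO1.[I-]
F8 | step 8 | tert-butyl (4S,7E,11E)-8,12,16-trimethyl-4-({[(trifluoromethyl)sulfonyl]oxy}methyl)heptadeca-7,11,15-trienoate | CC(C)(C)OC(=O)CC[C@H](CC/C=C(\C)CC/C=C(\C)CCC=C(C)C)COS(=O)(=O)C(F)(F)F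
F9 | step 8 | methyl 2-formyl-3-(phenylsulfonyl)propanoate | COC(=O)C(C=O)CS(=O)(=O)c1ccccc1
F10 | step 8 | sodium (Z)-3-methoxy-3-oxo-2-(phenylsulfonylmethyl)prop-1-en-1-olate | [Na+].[O-]/C=C(\CS(=O)(=O)c1ccccc1)C(=O)OC
F11 | step 6 | (4R)-4-benzyl-3-[(2S,5E,9E)-6,10,14-trimethyl-2-(prop-2-en-1-yl)pentadeca-5,9,13-trienoyl]-1,3-oxazolidin-2-one | C=CC[C@H](CC/C=C(\C)CC/C=C(\C)CCC=C(C)C)C(=O)N1C(=O)OC[C@H]1Cc1ccccc1
F12 | step 6 | (4R)-4-benzyl-3-[(2S,5E,9E)-2-(3-hydroxypropyl)-6,10,14-trimethylpentadeca-5,9,13-trienoyl]-1,3-oxazolidin-2-one | OCCC[C@H](CC/C=C(\C)CC/C=C(\C)CCC=C(C)C)C(=O)N1C(=O)OC[C@H]1Cc1ccccc1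
F13 | step 6 | (4S,7E,11E)-4-[(4R)-4-benzyl-2-oxo-1,3-oxazolidine-3-carbonyl]-8,12,16-trimethylheptadeca-7,11,15-trienoic acid | OC(=O)CC[C@H](CC/C=C(\C)CC/C=C(\C)CCC=C(C)C)C(=O)N1C(=O)OC[C@H]1Cc1ccccc1
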